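**Plan**
- Retrosynthesis: the three aryl methyl ethers are cleaved last. Ring A (C1 bears the ethylene bridge, C3 the hydroxyl) is cut at C1–C2 and C5–C6, giving a 1‑methoxy‑3‑silyloxybutadiene (C2–C5) and a nitroalkene (C1, C6).
- The nitroalkene goes back by a nitroaldol disconnection to a 3‑arylpropanal, the diaryl ether by C–O coupling to a ring C phenol and a ring B bromide, and the ring C–ring D bridge by olefination and hydrogenation.
- Forward: rings D and C are joined (steps 1–3), ring B is attached through oxygen (step 4), the side chain is taken to the nitroalkene (steps 5–7), ring A is built de novo (step 8) and the ethers are removed (step 9).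
- Enabling feature: ring A carries only O on C3 and the bridge carbon on C1 (1,3), with H on C2, C4, C5 and C6. C3 can therefore be the oxygenated diene carbon, C2 the free diene terminus and C1 the β‑carbon of a dienophile whose activating group on C6 is lost afterwards.
- Stereochemistry: the target has no stereocentre and no stereogenic double bond. The stilbene geometry, the carbinol centre and the cycloadduct centres are all transient.

Key step: step 8

Assumption: 1, 2, 4, 7, 10 and 14 are treated as catalogue chemicals.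

**Route**

Step 1
Reactants: 1 2‑(chloromethyl)‑1,4‑dimethoxybenzene (2,5‑dimethoxybenzyl chloride); 2 triphenylphosphine
Product: 3 (2,5‑dimethoxybenzyl)triphenylphosphonium chloride
Conditions: PPh3 (1.05 equiv), toluene, 110 °C; salt collected by filtration
Reagents that add atoms: none
Why: SN2 quaternisation of triphenylphosphine by a reactive benzylic chloride should give the phosphonium salt, which precipitates from hot toluene.

Step 2
Reactants: 3 (2,5‑dimethoxybenzyl)triphenylphosphonium chloride; 4 3‑(benzyloxy)‑4‑methoxybenzaldehyde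
Product: 5 2‑(benzyloxy)‑4‑[2‑(2,5‑dimethoxyphenyl)ethenyl]‑1‑methoxybenzene (E/Z mixture)
Conditions: KOtBu (1.2 equiv), THF, 0 °C; then 4, 0 °C → rt
Reagents that add atoms: none
Why: Wittig olefination of an aromatic aldehyde with a semi‑stabilised benzylic ylide is dependable, and the mixed alkene geometry is of no consequence because the double bond is saturated in the next step.

Step 3
Reactants: 5 2‑(benzyloxy)‑4‑[2‑(2,5‑dimethoxyphenyl)ethenyl]‑1‑methoxybenzene
Product: 6 5‑[2‑(2,5‑dimethoxyphenyl)ethyl]‑2‑methoxyphenol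
Conditions: H2 (1 atm), 10% Pd/C, EtOAc/MeOH, rt
Reagents that add atoms: none
Why: heterogeneous catalytic hydrogenation should saturate the stilbene and hydrogenolyse the benzyl ether in one operation, while the aryl methyl ethers are inert.

Step 4
Reactants: 6 5‑[2‑(2,5‑dimethoxyphenyl)ethyl]‑2‑methoxyphenol; 7 methyl 3‑(4‑bromophenyl)propanoate
Product: 8 methyl 3‑[4‑[5‑[2‑(2,5‑dimethoxyphenyl)ethyl]‑2‑methoxyphenoxy]phenyl]propanoate
Conditions: CuI (10 mol%), N,N‑dimethylglycine hydrochloride (30 mol%), Cs2CO3 (2 equiv), 1,4‑dioxane, 90 °C, Ar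
Reagents that add atoms: none
Why: the amino‑acid‑accelerated Ullmann diaryl ether coupling joins a phenoxide to an aryl bromide at moderate temperature, and the carbonate base is too weak to enolise or condense the aliphatic ester.

Step 5
Reactants: 8 methyl 3‑[4‑[5‑[2‑(2,5‑dimethoxyphenyl)ethyl]‑2‑methoxyphenoxy]phenyl]propanoate
Product: 9 3‑[4‑[5‑[2‑(2,5‑dimethoxyphenyl)ethyl]‑2‑methoxyphenoxy]phenyl]propanal
Conditions: iBu2AlH (DIBAL‑H, 1.1 equiv), CH2Cl2, −78 °C; MeOH quench at −78 °C, aq. potassium sodium tartrate (KNaC4H4O6)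
Reagents that add atoms: none
Why: partial ester reduction with one equivalent of DIBAL‑H at −78 °C should stop at the aluminium hemiacetal, which releases the aldehyde only on hydrolytic work‑up, and the aryl ethers do not react.

Step 6
Reactants: 9 3‑[4‑[5‑[2‑(2,5‑dimethoxyphenyl)ethyl]‑2‑methoxyphenoxy]phenyl]propanal; 10 nitromethane
Product: 11 4‑[4‑[5‑[2‑(2,5‑dimethoxyphenyl)ethyl]‑2‑methoxyphenoxy]phenyl]‑1‑nitrobutan‑2‑ol (racemic)
Conditions: MeNO2 (10 equiv), KOtBu (10 mol%), THF/tBuOH 1:1, 0 °C → rt; AcOH quench, excess MeNO2 removed in vacuo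
Reagents that add atoms: none
Why: the Henry (nitroaldol) addition of nitromethane to an unhindered aliphatic aldehyde under catalytic base is standard, and the racemic carbinol centre it creates is destroyed in step 7.

Step 7
Reactants: 11 4‑[4‑[5‑[2‑(2,5‑dimethoxyphenyl)ethyl]‑2‑methoxyphenoxy]phenyl]‑1‑nitrobutan‑2‑ol
Product: 13 (E)‑4‑[4‑[5‑[2‑(2,5‑dimethoxyphenyl)ethyl]‑2‑methoxyphenoxy]phenyl]‑1‑nitrobut‑1‑ene, via mesylate 12 (not isolated)
Conditions: MsCl (1.2 equiv), Et3N (2.5 equiv), CH2Cl2, 0 °C, 30 min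
Reagents that add atoms: none
Why: O‑mesylation followed by E1cB elimination through the nitronate should give the conjugated nitroalkene as the thermodynamically preferred (E) isomer, and the short reaction time at 0 °C limits base‑induced deconjugation.

Step 8
Reactants: 13 (E)‑4‑[4‑[5‑[2‑(2,5‑dimethoxyphenyl)ethyl]‑2‑methoxyphenoxy]phenyl]‑1‑nitrobut‑1‑ene; 14 (E)‑1‑methoxy‑3‑(trimethylsilyloxy)buta‑1,3‑diene
Product: 17 3‑[2‑[4‑[5‑[2‑(2,5‑dimethoxyphenyl)ethyl]‑2‑methoxyphenoxy]phenyl]ethyl]phenol, via cycloadduct 15 (not isolated), via nitroenone 16 (not isolated)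
Conditions: 14 (2.5 equiv), toluene, 100 °C, sealed tube; then 0.1 M aq. HCl (cat.), THF, 0 °C → rt; then DBU (3 equiv), rt → 40 °C
Reagents that add atoms: none
Why: A thermal, normal‑electron‑demand Diels–Alder reaction should join the unsubstituted diene terminus C4, the most nucleophilic carbon because both oxygen donors feed it, to the chain‑bearing β‑carbon of the nitroalkene and the methoxy‑bearing C1 to the nitro‑bearing α‑carbon, so ring A closes as a six‑membered carbocycle in one suprafacial [4+2] event that makes both new C–C bonds. The closest known reaction type is the cycloaddition of 1‑alkoxy‑3‑silyloxybutadienes to nitroalkenes serving as alkyne equivalents, followed by aromatisation through loss of alcohol and nitrous acid. Dilute acid is applied first so that the silyl enol ether is hydrolysed and methanol is eliminated toward the new ketone, giving nitroenone 16; DBU then expels nitrite across C4–C5 and the resulting cyclohexa‑2,4‑dienone tautomerises to the phenol. The three stereocentres of 15 are all erased on aromatisation, so endo/exo selectivity does not matter. The selectivity needed is regiochemical, the chain having to end up meta to the oxygen, and it is secured by the matched polarisation of the donor‑substituted diene and the nitro group; leaving out Lewis acids avoids the competing hetero‑Diels–Alder mode in which the nitroalkene reacts as a heterodiene.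

Step 9
Reactants: 17 3‑[2‑[4‑[5‑[2‑(2,5‑dimethoxyphenyl)ethyl]‑2‑methoxyphenoxy]phenyl]ethyl]phenol
Product: 18 2‑[2‑[4‑hydroxy‑3‑[4‑[2‑(3‑hydroxyphenyl)ethyl]phenoxy]phenyl]ethyl]benzene‑1,4‑diol
Conditions: BBr3 (8 equiv), CH2Cl2, −78 °C → rt; MeOH then H2O at 0 °C; work‑up under Ar with aq. Na2S2O4
Reagents that add atoms: none
Why: Lewis‑acid O‑demethylation with BBr3 cleaves aryl methyl ethers by bromide attack on the methyl group of the boron‑complexed ether and should leave the diaryl ether and the bibenzyl bridges intact, and the reducing, air‑free work‑up protects the hydroquinone ring D.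

**Compound list**
1 | 2‑(chloromethyl)‑1,4‑dimethoxybenzene | COc1ccc(OC)c(CCl)c1 | starting material
2 | triphenylphosphine | c1ccc(cc1)P(c1ccccc1)c1ccccc1 | starting material
3 | (2,5‑dimethoxybenzyl)triphenylphosphonium chloride | COc1ccc(OC)c(C[P+](c2ccccc2)(c2ccccc2)c2ccccc2)c1.[Cl-] | intermediate
4 | 3‑(benzyloxy)‑4‑methoxybenzaldehyde | COc1ccc(C=O)cc1OCc1ccccc1 | starting material
5 | 2‑(benzyloxy)‑4‑[2‑(2,5‑dimethoxyphenyl)ethenyl]‑1‑methoxybenzene, E/Z mixture | COc1ccc(C=Cc2cc(OC)ccc2OC)cc1OCc1ccccc1 | intermediate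
6 | 5‑[2‑(2,5‑dimethoxyphenyl)ethyl]‑2‑methoxyphenol | COc1ccc(CCc2cc(OC)ccc2OC)cc1O | intermediate
7 | methyl 3‑(4‑bromophenyl)propanoate | COC(=O)CCc1ccc(Br)cc1 | starting material
8 | methyl 3‑[4‑[5‑[2‑(2,5‑dimethoxyphenyl)ethyl]‑2‑methoxyphenoxy]phenyl]propanoate | COC(=O)CCc1ccc(Oc2cc(CCc3cc(OC)ccc3OC)ccc2OC)cc1 | intermediate
9 | 3‑[4‑[5‑[2‑(2,5‑dimethoxyphenyl)ethyl]‑2‑methoxyphenoxy]phenyl]propanal | O=CCCc1ccc(Oc2cc(CCc3cc(OC)ccc3OC)ccc2OC)cc1 | intermediate
10 | nitromethane | C[N+](=O)[O-] | starting material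
11 | 4‑[4‑[5‑[2‑(2,5‑dimethoxyphenyl)ethyl]‑2‑methoxyphenoxy]phenyl]‑1‑nitrobutan‑2‑ol, racemic | [O-][N+](=O)CC(O)CCc1ccc(Oc2cc(CCc3cc(OC)ccc3OC)ccc2OC)cc1 | intermediate
12 | 4‑[4‑[5‑[2‑(2,5‑dimethoxyphenyl)ethyl]‑2‑methoxyphenoxy]phenyl]‑1‑nitrobutan‑2‑yl methanesulfonate, racemic, not isolated | CS(=O)(=O)OC(C[N+](=O)[O-])CCc1ccc(Oc2cc(CCc3cc(OC)ccc3OC)ccc2OC)cc1 | intermediate
13 | (E)‑4‑[4‑[5‑[2‑(2,5‑dimethoxyphenyl)ethyl]‑2‑methoxyphenoxy]phenyl]‑1‑nitrobut‑1‑ene | [O-][N+](=O)/C=C/CCc1ccc(Oc2cc(CCc3cc(OC)ccc3OC)ccc2OC)cc1 | intermediate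
14 | (E)‑1‑methoxy‑3‑(trimethylsilyloxy)buta‑1,3‑diene | CO/C=C/C(=C)O[Si](C)(C)C | starting material
15 | [5‑[2‑[4‑[5‑[2‑(2,5‑dimethoxyphenyl)ethyl]‑2‑methoxyphenoxy]phenyl]ethyl]‑3‑methoxy‑4‑nitrocyclohex‑1‑en‑1‑yl]oxy‑trimethylsilane, racemic, 4,5‑trans, both C3 epimers, one enantiomer drawn, not isolated | COC1C=C(O[Si](C)(C)C)C[C@@H](CCc2ccc(Oc3cc(CCc4cc(OC)ccc4OC)ccc3OC)cc2)[C@@H]1[N+](=O)[O-] | intermediate
16 | 5‑[2‑[4‑[5‑[2‑(2,5‑dimethoxyphenyl)ethyl]‑2‑methoxyphenoxy]phenyl]ethyl]‑4‑nitrocyclohex‑2‑en‑1‑one, racemic, 4,5‑trans expected, one enantiomer drawn, not isolated | O=C1C=C[C@@H]([N+](=O)[O-])[C@H](CCc2ccc(Oc3cc(CCc4cc(OC)ccc4OC)ccc3OC)cc2)C1 | intermediate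
17 | 3‑[2‑[4‑[5‑[2‑(2,5‑dimethoxyphenyl)ethyl]‑2‑methoxyphenoxy]phenyl]ethyl]phenol | Oc1cccc(CCc2ccc(Oc3cc(CCc4cc(OC)ccc4OC)ccc3OC)cc2)c1 | intermediate
18 | 2‑[2‑[4‑hydroxy‑3‑[4‑[2‑(3‑hydroxyphenyl)ethyl]phenoxy]phenyl]ethyl]benzene‑1,4‑diol | Oc1cccc(CCc2ccc(Oc3cc(CCc4cc(O)ccc4O)ccc3O)cc2)c1 | target

**Summary**
Total step count: 9. Longest linear sequence: 9 steps (1 → 18); 2, 4, 7, 10 and 14 enter as purchased partners.

**Steps most likely to fail**

Step 8. The β‑alkyl nitroalkene is a weaker dienophile than an aryl‑conjugated one, so thermal desilylation or polymerisation of the diene and oligomerisation of the nitroalkene may outrun the cycloaddition, and the final loss of nitrite may stall. The fallback sets out from 13 and changes the donor on the diene from methoxy to dimethylamino. The commercial (E)‑1‑(dimethylamino)‑3‑(tert‑butyldimethylsilyloxy)buta‑1,3‑diene should add to nitroalkenes at 0 °C to room temperature in CH2Cl2 with the same regiochemistry, giving the amino silyl enol ether cycloadduct F1. Treatment with 1 M aq. HCl in THF should cleave the silyl ether and eliminate dimethylamine, so the sequence comes back to the route at nitroenone 16, which DBU takes on to 17 as in step 8.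

Step 4. Copper‑mediated C–O bond formation between the ortho‑methoxy‑hindered phenoxide and an unactivated aryl bromide may be slow, so that hydrodebromination or ester cleavage competes. The fallback sets out from 6 and uses nucleophilic aromatic substitution on 4‑fluorobenzaldehyde (K2CO3, DMF, 130 °C) to give 4‑[5‑[2‑(2,5‑dimethoxyphenyl)ethyl]‑2‑methoxyphenoxy]benzaldehyde F2. A Horner–Wadsworth–Emmons reaction with triethyl phosphonoacetate (NaH, THF, 0 °C → rt) gives the ethyl cinnamate F3, and hydrogenation (H2, 10% Pd/C, EtOAc) gives the saturated ethyl ester F4. Partial reduction of F4 with DIBAL‑H under the conditions of step 5 rejoins the route at 9.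

Step 5. Premature collapse of the aluminium hemiacetal leads to over‑reduction to the primary alcohol, and the enolisable aldehyde may be lost on chromatography. The fallback sets out from 8: full reduction with LiAlH4 (THF, 0 °C) gives 3‑[4‑[5‑[2‑(2,5‑dimethoxyphenyl)ethyl]‑2‑methoxyphenoxy]phenyl]propan‑1‑ol F5, and Swern oxidation ((COCl)2, DMSO, Et3N, CH2Cl2, −78 °C) returns to the route at 9.

**Further compounds**
F1 | step 8 | tert‑butyl‑[[3‑(dimethylamino)‑5‑[2‑[4‑[5‑[2‑(2,5‑dimethoxyphenyl)ethyl]‑2‑methoxyphenoxy]phenyl]ethyl]‑4‑nitrocyclohex‑1‑en‑1‑yl]oxy]dimethylsilane, racemic, 4,5‑trans, one enantiomer drawn | CN(C)C1C=C(O[Si](C)(C)C(C)(C)C)C[C@@H](CCc2ccc(Oc3cc(CCc4cc(OC)ccc4OC)ccc3OC)cc2)[C@@H]1[N+](=O)[O-]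
F2 | step 4 | 4‑[5‑[2‑(2,5‑dimethoxyphenyl)ethyl]‑2‑methoxyphenoxy]benzaldehyde | O=Cc1ccc(Oc2cc(CCc3cc(OC)ccc3OC)ccc2OC)cc1
F3 | step 4 | ethyl (E)‑3‑[4‑[5‑[2‑(2,5‑dimethoxyphenyl)ethyl]‑2‑methoxyphenoxy]phenyl]prop‑2‑enoate | CCOC(=O)/C=C/c1ccc(Oc2cc(CCc3cc(OC)ccc3OC)ccc2OC)cc1
F4 | step 4 | ethyl 3‑[4‑[5‑[2‑(2,5‑dimethoxyphenyl)ethyl]‑2‑methoxyphenoxy]phenyl]propanoate | CCOC(=O)CCc1ccc(Oc2cc(CCc3cc(OC)ccc3OC)ccc2OC)cc1
F5 | step 5 | 3‑[4‑[5‑[2‑(2,5‑dimethoxyphenyl)ethyl]‑2‑methoxyphenoxy]phenyl]propan‑1‑ol | OCCCc1ccc(Oc2cc(CCc3cc(OC)ccc3OC)ccc2OC)cc1
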